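**Assumptions (one line each)**
- Cassine numbering is used: N1, C2 (methyl), C3 (oxygen), C6 (11-oxododecyl). The target SMILES corresponds to (2R,3R,6S), with all three substituents cis.
- In Step 7 the (S)-ligand is written as giving the (2R,3R,6S) series. The sense of induction is unproven and must be assigned experimentally; if it is opposite, use the (R)-ligand and change nothing else.
- Compounds 1, 4 and 12 are taken to be catalogue chemicals.

**Retrosynthetic overview**
1. Ester C–O bond: target ⇒ N-Boc piperidinol 11 + 4-O-TBS-ferulic acid 13.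
2. Piperidine stereotriad (C2, C3, C6): all-cis piperidine 9 ⇒ flat pyridine 8 by one Ir-catalysed asymmetric hydrogenation (the proposed new step).
3. C6–side-chain bond: 8 ⇒ iodopyridine 3 + dodec-11-yn-2-one 6 by Sonogashira coupling, then alkyne saturation.
4. 3 comes from 2-methylpyridin-3-ol (iodination, silylation); 6 comes from undec-10-ynoic acid (Weinreb amide, MeMgBr).
5. Ring order: no ring is cyclised. The pyridine is bought and becomes the piperidine by dearomatising hydrogenation; the guaiacyl ring arrives intact with ferulic acid.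

**Route**

Step 1
Reactants: 1, 2-methylpyridin-3-ol
Product: 2, 6-iodo-2-methylpyridin-3-ol
Conditions: I2 (1.0 equiv), Na2CO3, H2O, rt; then AcOH to pH 5
Reagents that add atoms: iodine, II
Why: Electrophilic aromatic iodination of the pyridinolate; with C2 blocked by methyl, the oxide directs iodine to C6 (para to O, α to N), the usual regiochemistry for 3-hydroxypyridines.

Step 2
Reactants: 2, 6-iodo-2-methylpyridin-3-ol
Product: 3, 6-iodo-2-methyl-3-[(triisopropylsilyl)oxy]pyridine
Conditions: TIPSCl, imidazole, DMF, rt
Reagents that add atoms: triisopropylsilyl chloride, CC(C)[Si](Cl)(C(C)C)C(C)C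
Why: Imidazole-mediated O-silylation; the bulky TIPS ether survives Sonogashira coupling and HCl salt formation, and later blocks keto tautomerisation during ring hydrogenation.

Step 3
Reactants: 4, undec-10-ynoic acid
Product: 5, N-methoxy-N-methylundec-10-ynamide
Conditions: CDI, CH2Cl2, rt; then MeNH(OMe)·HCl, rt
Reagents that add atoms: N,O-dimethylhydroxylamine hydrochloride, CNOC.Cl
Why: Weinreb amide formation through the acyl imidazolide; the terminal alkyne is inert.

Step 4
Reactants: 5, N-methoxy-N-methylundec-10-ynamide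
Product: 6, dodec-11-yn-2-one
Conditions: MeMgBr (2.2 equiv), THF, −20 → 0 °C; aq NH4Cl
Reagents that add atoms: methylmagnesium bromide, C[Mg]Br
Why: Weinreb ketone synthesis; the chelated tetrahedral intermediate prevents over-addition, and addition to the amide is faster than alkyne deprotonation at ≤0 °C (any acetylide formed only consumes the excess Grignard).

Step 5
Reactants: 3, 6-iodo-2-methyl-3-[(triisopropylsilyl)oxy]pyridine; 6, dodec-11-yn-2-one
Product: 7, 12-{6-methyl-5-[(triisopropylsilyl)oxy]pyridin-2-yl}dodec-11-yn-2-one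
Conditions: PdCl2(PPh3)2 (2 mol%), CuI (4 mol%), Et3N/THF, rt
Reagents that add atoms: none
Why: Sonogashira coupling; the 2-iodopyridine undergoes fast oxidative addition, and the ketone and aryl silyl ether tolerate the mild amine base.

Step 6
Reactants: 7, 12-{6-methyl-5-[(triisopropylsilyl)oxy]pyridin-2-yl}dodec-11-yn-2-one
Product: 8, 12-{6-methyl-5-[(triisopropylsilyl)oxy]pyridin-2-yl}dodecan-2-one
Conditions: H2 (1 atm), 10% Pd/C, EtOAc, rt
Reagents that add atoms: none
Why: Heterogeneous catalytic hydrogenation of the alkyne to the alkane; at 1 atm under neutral conditions the pyridine ring, dialkyl ketone and silyl ether are untouched.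

Step 7
Reactants: 8, 12-{6-methyl-5-[(triisopropylsilyl)oxy]pyridin-2-yl}dodecan-2-one
Product: 9, (2R,3R,6S)-2-methyl-6-(11-oxododecyl)-3-[(triisopropylsilyl)oxy]piperidine (all-cis)
Conditions: HCl (1.05 equiv, Et2O), evaporate to 8·HCl; [Ir(cod)Cl]2 (2 mol%), (S)-DifluorPhos (4.4 mol%), H2 (60 bar), anhydrous CH2Cl2/1,4-dioxane (1:1), 40 °C; then aq NaHCO3
Reagents that add atoms: none
Why: Proposed new method: Ir/chiral bisphosphine/chloride-catalysed enantioselective hydrogenation of an N–H 2,6-dialkyl-3-silyloxypyridinium chloride, in which N-protonation activates the ring (N-benzylation is impractical for a 2,6-disubstituted pyridine) and keeps the product as a non-coordinating ammonium salt, reduction proceeds by stepwise outer-sphere Ir–H hydride transfer and C-protonation (1,4-hydride addition, then enamine protonation to the 2- and 6-iminium ions, then hydride delivery to each C=N), the chiral Ir–H chooses the face of the first iminium, C3 is set by dynamic kinetic resolution of the rapidly equilibrating enamine/α-silyloxy-iminium pair (hydride adds anti to the pseudoaxial OTIPS, giving 2,3-cis), the last hydride adds axially to the half-chair iminium (2,6-cis), and the O-TIPS group prevents tautomerisation to an epimerisable piperidin-3-one, so C2, C3 and C6 are all set here while the isolated ketone is not reduced because hydride goes only to cationic C=N; the closest known reaction type is Ir–bisphosphine asymmetric hydrogenation of 2-substituted and 2,3-disubstituted pyridinium halide salts, which has not been shown for 2,6-dialkyl-3-oxypyridines.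

Step 8
Reactants: 9, (2R,3R,6S)-2-methyl-6-(11-oxododecyl)-3-[(triisopropylsilyl)oxy]piperidine
Product: 10, tert-butyl (2R,3R,6S)-2-methyl-6-(11-oxododecyl)-3-[(triisopropylsilyl)oxy]piperidine-1-carboxylate
Conditions: Boc2O (3 equiv), Et3N, MeCN, 60 °C
Reagents that add atoms: di-tert-butyl dicarbonate, CC(C)(C)OC(=O)OC(=O)OC(C)(C)C
Why: Carbamate (Boc) protection of the secondary amine; heat and excess reagent are needed because nitrogen is flanked by two α-substituents, and no stereocentre is touched.

Step 9
Reactants: 10, tert-butyl (2R,3R,6S)-2-methyl-6-(11-oxododecyl)-3-[(triisopropylsilyl)oxy]piperidine-1-carboxylate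
Product: 11, tert-butyl (2R,3R,6S)-3-hydroxy-2-methyl-6-(11-oxododecyl)piperidine-1-carboxylate
Conditions: TBAF, THF, rt → 45 °C
Reagents that add atoms: none
Why: Fluoride-mediated desilylation driven by Si–F bond formation; the Boc group and ketone are inert and the C3–O bond is not broken.

Step 10
Reactants: 12, (E)-ferulic acid
Product: 13, (E)-3-{4-[(tert-butyldimethylsilyl)oxy]-3-methoxyphenyl}prop-2-enoic acid
Conditions: TBSCl (2.5 equiv), imidazole, DMF, rt; then AcOH/THF/H2O, rt
Reagents that add atoms: tert-butyldimethylsilyl chloride, CC(C)(C)[Si](C)(C)Cl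
Why: Bis-silylation followed by selective hydrolysis of the far more labile silyl ester leaves the phenol TBS ether; the E-alkene is unaffected.

Step 11
Reactants: 11, tert-butyl (2R,3R,6S)-3-hydroxy-2-methyl-6-(11-oxododecyl)piperidine-1-carboxylate; 13, 4-O-TBS-(E)-ferulic acid
Product: 14, tert-butyl (2R,3R,6S)-3-{[(E)-3-(4-[(tert-butyldimethylsilyl)oxy]-3-methoxyphenyl)prop-2-enoyl]oxy}-2-methyl-6-(11-oxododecyl)piperidine-1-carboxylate
Conditions: EDC·HCl (2 equiv), DMAP (1 equiv), CH2Cl2, rt
Reagents that add atoms: none
Why: Steglich esterification; acylation at oxygen retains C3 configuration, and in the N-Boc piperidine A(1,3) strain puts the 2-Me and 6-alkyl groups axial so the 3-OH is equatorial and accessible.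

Step 12
Reactants: 14, N-Boc, O-TBS-protected feruloyl ester
Product: 15, tert-butyl (2R,3R,6S)-3-{[(E)-3-(4-hydroxy-3-methoxyphenyl)prop-2-enoyl]oxy}-2-methyl-6-(11-oxododecyl)piperidine-1-carboxylate
Conditions: TBAF (1.1 equiv), AcOH (1.1 equiv), THF, 0 °C
Reagents that add atoms: none
Why: Buffered fluoride cleavage of the aryl silyl ether; AcOH suppresses phenoxide or fluoride attack on the ester, and with nitrogen still Boc-protected no O→N acyl shift can occur.

Step 13
Reactants: 15, N-Boc feruloyl ester
Product: 16, (+)-3-O-feruloylcassine, (2R,3R,6S)-2-methyl-6-(11-oxododecyl)piperidin-3-yl (E)-3-(4-hydroxy-3-methoxyphenyl)prop-2-enoate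
Conditions: 4 M HCl in dioxane, CH2Cl2, 0 °C → rt; then cold aq NaHCO3
Reagents that add atoms: none
Why: Acidolytic Boc removal (loss of tert-butyl cation and CO2); the enoate ester, ketone and phenol are stable to anhydrous HCl, and the amine is freed only on brief bicarbonate work-up.

**Compound list**
1 | 2-methylpyridin-3-ol | Cc1ncccc1O | starting material
2 | 6-iodo-2-methylpyridin-3-ol | Cc1nc(I)ccc1O | intermediate
3 | 6-iodo-2-methyl-3-[(triisopropylsilyl)oxy]pyridine | Cc1nc(I)ccc1O[Si](C(C)C)(C(C)C)C(C)C | intermediate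
4 | undec-10-ynoic acid | C#CCCCCCCCCC(=O)O | starting material
5 | N-methoxy-N-methylundec-10-ynamide | C#CCCCCCCCCC(=O)N(C)OC | intermediate
6 | dodec-11-yn-2-one | C#CCCCCCCCCC(C)=O | intermediate
7 | 12-{6-methyl-5-[(triisopropylsilyl)oxy]pyridin-2-yl}dodec-11-yn-2-one | CC(=O)CCCCCCCCC#Cc1ccc(O[Si](C(C)C)(C(C)C)C(C)C)c(C)n1 | intermediate
8 | 12-{6-methyl-5-[(triisopropylsilyl)oxy]pyridin-2-yl}dodecan-2-one | CC(=O)CCCCCCCCCCc1ccc(O[Si](C(C)C)(C(C)C)C(C)C)c(C)n1 | intermediate
9 | (2R,3R,6S)-2-methyl-6-(11-oxododecyl)-3-[(triisopropylsilyl)oxy]piperidine | CC(C)[Si](O[C@@H]1CC[C@H](CCCCCCCCCCC(C)=O)N[C@@H]1C)(C(C)C)C(C)C | intermediate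
10 | tert-butyl (2R,3R,6S)-2-methyl-6-(11-oxododecyl)-3-[(triisopropylsilyl)oxy]piperidine-1-carboxylate | CC(C)[Si](O[C@@H]1CC[C@H](CCCCCCCCCCC(C)=O)N(C(=O)OC(C)(C)C)[C@@H]1C)(C(C)C)C(C)C | intermediate
11 | tert-butyl (2R,3R,6S)-3-hydroxy-2-methyl-6-(11-oxododecyl)piperidine-1-carboxylate | O[C@@H]1CC[C@H](CCCCCCCCCCC(C)=O)N(C(=O)OC(C)(C)C)[C@@H]1C | intermediate
12 | (E)-ferulic acid | COc1cc(/C=C/C(=O)O)ccc1O | starting material
13 | (E)-3-{4-[(tert-butyldimethylsilyl)oxy]-3-methoxyphenyl}prop-2-enoic acid | COc1cc(/C=C/C(=O)O)ccc1O[Si](C)(C)C(C)(C)C | intermediate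
14 | N-Boc, 4'-O-TBS 3-O-feruloylcassine | COc1cc(/C=C/C(=O)O[C@@H]2CC[C@H](CCCCCCCCCCC(C)=O)N(C(=O)OC(C)(C)C)[C@@H]2C)ccc1O[Si](C)(C)C(C)(C)C | intermediate
15 | N-Boc 3-O-feruloylcassine | COc1cc(/C=C/C(=O)O[C@@H]2CC[C@H](CCCCCCCCCCC(C)=O)N(C(=O)OC(C)(C)C)[C@@H]2C)ccc1O | intermediate
16 | (+)-3-O-feruloylcassine | COc1cc(/C=C/C(=O)O[C@@H]2CC[C@H](CCCCCCCCCCC(C)=O)N[C@@H]2C)ccc1O | target

**Totals**
- Total step count: 13.
- Longest linear sequence: 10 steps (1 → 2 → 3 → 7 → 8 → 9 → 10 → 11 → 14 → 15 → 16; Steps 1, 2, 5, 6, 7, 8, 9, 11, 12, 13).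

**Three steps most likely to fail, with fallbacks**
1. **Step 7 (proposed new asymmetric hydrogenation).** Risks are low turnover at the doubly α-substituted pyridinium, modest ee, or silyl loss to a piperidin-3-one. Fallback (known chemistry): mask the ketone of 8 as its dioxolane and hydrogenate the pyridine racemically over Rh/Al2O3 or PtO2, which gives the all-cis racemate by syn-facial addition. Then Boc-protect and desilylate to rac-11, and resolve it by separating its (1S)-camphanate ester diastereomers (then K2CO3/MeOH) or by preparative chiral SFC.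
2. **Step 11 (esterification of the hindered C3 alcohol).** Risk is N-acylurea formation or slow acylation. Fallback: acylate 11 with the small acid diethylphosphonoacetic acid (DIC/DMAP), then build the ferulate C=C on the substrate by Masamune–Roush Horner–Wadsworth–Emmons olefination (LiCl, DBU, MeCN) with 4-O-TBS-vanillin, which is E-selective.
3. **Step 8 (Boc protection of the 2,6-cis-disubstituted amine next to OTIPS).** Risk is incomplete carbamoylation. Fallback: skip N-protection. Desilylate 9 as its hydrochloride (HCl/MeOH) and O-acylate the ammonium salt chemoselectively with 4-O-acetylferuloyl chloride in CF3CO2H (acid-mediated O-acylation of amino alcohols), then remove the phenolic acetate with NH4OAc in aq MeOH.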